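## Structural features

The target is a trans-fused guaiane (1αH,5βH; α = lower face, β = upper face of the usual guaiane drawing). A cyclopentane (C1–C5) and a cycloheptane (C1, C5–C10) share the C1–C5 bond; C15 sits on C4, isopropyl on C7 and C14 on C10. There are seven stereocentres. C3/C4 (α-epoxide, 4β-methyl), C5, C1 and C10 (α-hydroxyl, β-methyl) are contiguous around the ring fusion; C7 (β-isopropyl) and C8 (β-isovanilloyloxy) are neighbours on the far side of the seven-membered ring. The C8 ester is cis to the isopropyl group and 1,3-anti to the tertiary C10 hydroxyl, which is syn to H1 and to the epoxide oxygen. Every H or O that must be added to the skeleton (H1, H7, H8, O10, epoxide O) lies on the α face, opposite H5. The fragile groups are the trisubstituted epoxide (acid), the tertiary carbinol (dehydration) and the aryl ester with its free phenol (base, nucleophiles). The real difficulty is relaying configuration from C5 across a flexible seven-membered ring, above all placing the C10 oxygen syn to H1. The key step exploits the unit C8(O)–C9H2–C10(C14), which lies between C7 and the C1–C5 edge of the five-membered ring: it is drawn back to a siloxycyclopropane (C8, C9, C10) with cis alkenyl groups C7=C6 and C1=C5, whose [3,3] shift forms C5–C6 and breaks C8–C10. In this design C14 is carried through the rearrangement as a methoxycarbonyl group and the silyl group is tert-butyldimethylsilyl; the carbon skeletons of cyclopropane and cycloheptadiene are unchanged.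

## Logic of the disconnections

30 ⇒ 29. Only the phenolic O–Si bond is cut. The free phenol would interfere with acylation, enolate formation and metal-mediated steps, so it stays masked to the end. The forward step must leave epoxide and ester untouched.

29 ⇒ 28. The two C–O bonds of the epoxide are cut. This removes the most acid-sensitive group and two stereocentres. The forward oxidation must reach the α face of C3=C4, which is the face hindered by C6, so it has to be delivered from the C10 hydroxyl.

28 ⇒ 27 ⇒ 26 ⇒ 25. The C4–C15 bond is cut back to an enol sulfonate and then to a C4 ketone masked as a dioxolane. This fixes the alkene at C3=C4 and lets C4 travel as a protected carbonyl. The forward enolisation must be kinetic toward C3 so that C5 is not epimerised.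

25 ⇒ 21 + 24, and 24 ⇒ 22. The ester C(=O)–O bond is cut, separating the aromatic acid from the terpenoid diol. The forward acylation must select the secondary C8 hydroxyl over the tertiary C10 hydroxyl.

21 ⇒ 20 ⇒ 19. The C8–H bond and then the C7–H bond are cut, leading back to the C7=C8 silyl enol ether. Two stereocentres disappear. Forward, the proton must add to C7 and the hydride to C8 on the α face; the second is steered by the C10 hydroxyl.

19 ⇒ 17 ⇒ 16 ⇒ 15 ⇒ 14 ⇒ 13. C14 is returned to the ester oxidation level, then the C10–O bond and the C1–H bond are cut, giving a tetrasubstituted enoate. The ester is what allows C10 to be oxygenated through an enolate and C1 to be set by conjugate reduction. Forward, the reduction must give the trans ring fusion and the oxidant must attack the α face of C10.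

13 ⇒ 12. The C5–C6 bond is cut and C8–C10 re-formed. One ring, one skeletal bond and the C5 stereocentre are removed, leaving a monocyclic cyclopropane. The forward step needs the two alkenyl groups cis and a single enantiomer of 12.

12 ⇒ 6 + 11. The C9–C10 and C8–C9 bonds are cut, giving a carbenoid precursor for C10 and a 2-siloxydiene supplying C8 and C9. Because C9 is a terminal CH2, no tetrasubstituted enol ether of defined geometry is needed, and a chiral catalyst can set the absolute configuration. The demand is site selectivity for the enol ether alkene of 11.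

6 ⇒ 5 ⇒ 4 ⇒ 1 + 2, and 11 ⇒ 10 ⇒ 9 ⇒ 8 ⇒ 7. The diazo group, the ketal and the C1–C10 bond are removed on one side; the silyl group, one oxidation level, the C8–C9 bond and the C6 methylene on the other. Both branches end in commodity compounds and use only standard carbonyl chemistry.

## Other disconnections considered

Alternative 1: The cut is C1–C5, which opens the bicycle to a ten-membered ring. Forward, the trans-4,5-epoxide A2 of the achiral trienone A1 would be treated with BF3·OEt2 in a non-nucleophilic solvent. The epoxide opens at C5, the C1=C10 alkene attacks across the ring, and the C10 cation loses a C14 proton to give hydroxy dienone A3.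
- In its favour: one step makes both rings and two stereocentres from a fifteen-carbon precursor that already has the C4 oxygen and the C8 ketone. In step economy this is better than the chosen plan.
- Against it here: A1 is achiral, so the absolute configuration must come from a regio- and enantioselective epoxidation of one of two trisubstituted ring alkenes. After cyclisation the exocyclic C10 methylene must be hydrated with the hydroxyl α, the C4 carbinol dehydrated selectively toward C3, and the C7=C11 enone alkene reduced with control at C7.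
- Comparison: the ring fusion arises directly in the ring-forming event, which is equal to or better than the reduction used here. The C7, C8 and C10 problems are equal in both plans. The mechanism is a cationic, conformation-controlled cyclisation with several possible proton losses, against a concerted shift with chirality transfer here. Enantiocontrol is weaker than with a chiral carbenoid catalyst.

Alternative 2: The cuts are C1–C2 and C4–C5, annulating the five-membered ring onto a preformed seven-membered enone. Forward, silyl acetate A5 with Pd(OAc)2 and P(O-i-Pr)3 (reduced in the flask to zerovalent palladium) would give the methyl-substituted trimethylenemethane complex. It adds across the enone of A4, and an amidine base in the work-up equilibrates C1 to give trans-fused ketone A6.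
- In its favour: C7 and C8 are already fixed, cis, in A4 and never pass through an enolisable stage; this is better than the chosen plan. The ring fusion is set by true thermodynamic epimerisation next to the C10 ketone, also better than a dissolving-metal reduction. The C10 carbinol then comes from methyl addition.
- Against it here: A4 needs its own enantioselective synthesis with two adjacent stereocentres on a seven-membered ring. The exocyclic methylene on C3 is a carbon the target does not contain; it must be cleaved and the C3 ketone converted into the C3=C4 alkene. The methyl group must also be made to add to C10 on the β face.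
- Comparison: the mechanism is a stepwise zwitterionic Michael addition and ring closure with a regiochemical question for the substituted donor. Overall step count is about equal to the chosen plan.

Key step: step 8

Assumption: the sense of induction in step 8 is taken by analogy with styrene-type cyclopropanations by dirhodium prolinate catalysts, which points to Rh2(S-DOSP)4 for the (1S,2R)-cyclopropane 12; if the sense were opposite, the mirror-image catalyst would be used.

## Steps

Step 1
Reactants: 1 3-ethoxycyclopent-2-en-1-one; 2 methyl acetate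
Product: 4 methyl 2-(3-oxocyclopent-1-en-1-yl)acetate, via tertiary carbinol adduct 3 (not isolated)
Conditions: LiN(iPr)2, THF, −78 °C; add 1, −78 to 0 °C; then 1 M HCl, rt
Reagents that add atoms: water, O
Why: Stork–Danheiser sequence: the lithium ester enolate adds 1,2 to the vinylogous ester carbonyl, and aqueous acid hydrolyses the enol ether of 3 and dehydrates it, transposing the carbonyl to give the 3-substituted cyclopentenone.

Step 2
Reactants: 4 methyl 2-(3-oxocyclopent-1-en-1-yl)acetate
Product: 5 methyl 2-(1,4-dioxaspiro[4.4]non-6-en-7-yl)acetate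
Conditions: (TMSOCH2)2, TMSOTf (2 mol %), CH2Cl2, −78 °C; pyridine quench
Reagents that add atoms: 1,2-bis(trimethylsilyloxy)ethane, C[Si](C)(C)OCCO[Si](C)(C)C
Why: Noyori ketalisation at low temperature should convert the enone into its dioxolane without moving the ring alkene; the ketal later shields H5 from enolisation once C5 is stereogenic.

Step 3
Reactants: 5 methyl 2-(1,4-dioxaspiro[4.4]non-6-en-7-yl)acetate
Product: 6 methyl 2-diazo-2-(1,4-dioxaspiro[4.4]non-6-en-7-yl)acetate
Conditions: 4-acetamidobenzenesulfonyl azide, DBU, MeCN, 0 °C
Reagents that add atoms: 4-acetamidobenzenesulfonyl azide, CC(=O)Nc1ccc(S(=O)(=O)N=[N+]=[N-])cc1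
Why: Regitz diazo transfer to the methylene that is both allylic and α to the ester is the standard entry to vinyldiazoacetates; ketal and ring alkene are inert, and 6 is used fresh.

Step 4
Reactants: 7 3-methylbutanal
Product: 8 3-methyl-2-methylidenebutanal
Conditions: 37% aq. CH2O, pyrrolidine (10 mol %), EtCO2H (10 mol %), i-PrOH, 45 °C
Reagents that add atoms: formaldehyde, C=O
Why: Amine/acid-catalysed α-methylenation (Mannich-type condensation through the enamine, then elimination) should give the 2-substituted acrolein directly.

Step 5
Reactants: 8 3-methyl-2-methylidenebutanal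
Product: 9 4-methyl-3-methylidenepentan-2-ol (racemic)
Conditions: MeMgBr, Et2O, −78 to 0 °C; aq. NH4Cl
Reagents that add atoms: methylmagnesium bromide, C[Mg]Br
Why: Grignard 1,2-addition to the enal; the carbinol centre is racemic and is removed in the next step.

Step 6
Reactants: 9 4-methyl-3-methylidenepentan-2-ol
Product: 10 4-methyl-3-methylidenepentan-2-one
Conditions: Dess–Martin periodinane, NaHCO3, CH2Cl2, 0 °C to rt
Reagents that add atoms: none
Why: Dess–Martin oxidation of the secondary allylic alcohol under buffered, non-basic conditions that should avoid conjugate addition and dimerisation of the α-methylene ketone, which is used without storage.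

Step 7
Reactants: 10 4-methyl-3-methylidenepentan-2-one
Product: 11 tert-butyldimethyl[(4-methyl-3-methylidenepent-1-en-2-yl)oxy]silane
Conditions: TBSOTf, Et3N, CH2Cl2, 0 °C
Reagents that add atoms: tert-butyldimethylsilyl trifluoromethanesulfonate, CC(C)(C)[Si](C)(C)OS(=O)(=O)C(F)(F)F
Why: Soft enolisation and O-silylation; the methyl group is the only enolisable position, so only the cross-conjugated 2-siloxydiene can form and the new C8=C9 alkene has no geometric isomers.

Step 8
Reactants: 6 methyl 2-diazo-2-(1,4-dioxaspiro[4.4]non-6-en-7-yl)acetate; 11 tert-butyldimethyl[(4-methyl-3-methylidenepent-1-en-2-yl)oxy]silane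
Product: 13 methyl (5S)-8-(tert-butyldimethylsilyloxy)-4,4-(ethylenedioxy)-15-norguaia-1(10),7-dien-14-oate, via cis-divinylcyclopropane 12 (not isolated)
Conditions: Rh2(S-DOSP)4 (dirhodium tetrakis[(S)-N-(4-dodecylbenzenesulfonyl)prolinate], 1 mol %), 11 (3 equiv), hexanes, −78 °C (slow addition of 6) to rt, then 60 °C
Reagents that add atoms: none
Why: The dirhodium catalyst converts 6 into a donor/acceptor carbenoid that transfers C10 to the terminal CH2 (C9) of the siloxy-substituted alkene of 11, giving cyclopropane 12 with the cyclopentenyl group on C10 and the isopropylvinyl group on C8 cis, as is typical of vinylcarbenoid cyclopropanations. On warming, 12 should undergo the [3,3] sigmatropic (Cope) shift through a boat transition state with both alkenyl groups over the three-membered ring: C5 bonds to C6 while the C8–C10 σ bond breaks, leaving the C7=C8 silyl enol ether and the C1=C10 enoate. The closest known reaction type is the tandem cyclopropanation/Cope rearrangement of vinyldiazoacetates with oxygenated dienes (formal [4+3] cycloaddition). The seven-membered ring is closed by concerted four-atom ring expansion of the cyclopropane, not by an ionic or radical cyclisation. The only new stereocentre, C5, takes its configuration from C8 and C10 of 12 through the boat geometry, so it is fixed by the chiral prolinate ligands at the cyclopropanation. Site selectivity for the enol ether alkene over the isopropyl-substituted alkene should follow from its higher nucleophilicity, and reaction at the carbenoid carbon instead of the vinylogous position is favoured by the hydrocarbon solvent and the substituted vinyl terminus. The rearrangement should be easy because the breaking bond carries a donor (siloxy) and an acceptor (ester) and the only group pointing into the boat from the alkene termini is H5.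

Step 9
Reactants: 13 methyl (5S)-8-(tert-butyldimethylsilyloxy)-4,4-(ethylenedioxy)-15-norguaia-1(10),7-dien-14-oate
Product: 14 methyl (1αH,5βH)-8-(tert-butyldimethylsilyloxy)-4,4-(ethylenedioxy)-15-norguai-7-en-14-oate (mixture of C10 epimers)
Conditions: Li, NH3/THF, t-BuOH (1 equiv), −78 °C (inverse addition); NH4Cl
Reagents that add atoms: none
Why: Dissolving-metal (Birch-type) conjugate reduction of the tetrasubstituted enoate; by the Stork-type rule the β-carbanion at C1 should be protonated in the product-like geometry leading to the more stable trans ring fusion (H1 α, anti to H5), with electron transfer outrunning γ-deprotonation at C5 under inverse addition. C10 is left as a mixture that converges in step 10.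

Step 10
Reactants: 14 methyl (1αH,5βH)-8-(tert-butyldimethylsilyloxy)-4,4-(ethylenedioxy)-15-norguai-7-en-14-oate
Product: 15 methyl (1αH,5βH)-8-(tert-butyldimethylsilyloxy)-4,4-(ethylenedioxy)-10α-hydroxy-15-norguai-7-en-14-oate
Conditions: KN(SiMe3)2, THF, −78 °C; then trans-2-(phenylsulfonyl)-3-phenyloxaziridine, −78 °C; aq. NH4Cl
Reagents that add atoms: 2-(phenylsulfonyl)-3-phenyloxaziridine, O=S(=O)(N1OC1c1ccccc1)c1ccccc1
Why: Davis oxidation of the potassium ester enolate; the bulky oxaziridine should approach the exocyclic enolate carbon C10 along the equatorial trajectory on the α face, avoiding the C1–C5 and C9–C8 ring bonds and the axial H5 on the β face, which places OH α and the ester β.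

Step 11
Reactants: 15 methyl (1αH,5βH)-8-(tert-butyldimethylsilyloxy)-4,4-(ethylenedioxy)-10α-hydroxy-15-norguai-7-en-14-oate
Product: 16 (1αH,5βH)-8-(tert-butyldimethylsilyloxy)-4,4-(ethylenedioxy)-15-norguai-7-ene-10α,14-diol
Conditions: LiAlH4, THF, 0 °C
Reagents that add atoms: none
Why: Hydride reduction of the α-hydroxy ester to the 1,2-diol; silyl enol ether and ketal are inert to LiAlH4 at 0 °C and C10 is untouched.

Step 12
Reactants: 16 (1αH,5βH)-8-(tert-butyldimethylsilyloxy)-4,4-(ethylenedioxy)-15-norguai-7-ene-10α,14-diol
Product: 17 (1αH,5βH)-8-(tert-butyldimethylsilyloxy)-4,4-(ethylenedioxy)-10α-hydroxy-15-norguai-7-en-14-yl 4-methylbenzenesulfonate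
Conditions: TsCl, Et3N, DMAP (cat.), CH2Cl2, 0 °C
Reagents that add atoms: 4-methylbenzenesulfonyl chloride, Cc1ccc(S(=O)(=O)Cl)cc1
Why: Sulfonylation should be selective for the primary C14 hydroxyl because the tertiary C10 hydroxyl does not react with the sulfonyl chloride under amine base.

Step 13
Reactants: 17 (1αH,5βH)-8-(tert-butyldimethylsilyloxy)-4,4-(ethylenedioxy)-10α-hydroxy-15-norguai-7-en-14-yl 4-methylbenzenesulfonate
Product: 19 (1αH,5βH)-8-(tert-butyldimethylsilyloxy)-4,4-(ethylenedioxy)-15-norguai-7-en-10α-ol, via spiro-epoxide 18 (not isolated)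
Conditions: LiEt3BH, THF, 0 °C to rt
Reagents that add atoms: none
Why: The lithium alkoxide at C10 displaces the neopentyl-type sulfonate (3-exo-tet) to give spiro-epoxide 18, which the trialkylborohydride opens at the primary carbon; the C10–O bond is never broken, so the 10α-hydroxy/10β-methyl arrangement follows from step 10.

Step 14
Reactants: 19 (1αH,5βH)-8-(tert-butyldimethylsilyloxy)-4,4-(ethylenedioxy)-15-norguai-7-en-10α-ol
Product: 20 (1αH,5βH,7αH)-4,4-(ethylenedioxy)-10α-hydroxy-15-norguaian-8-one
Conditions: Bu4NF, AcOH (1:1.2), THF, −40 to −20 °C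
Reagents that add atoms: none
Why: Fluoride cleaves the silyl enol ether and acetic acid protonates the enolate at C7 under kinetic control; in the trans-fused ring C5, C1 and C10 are folded toward the β face of the C7=C8 plane, so the proton should arrive on the exposed α face (H7 α, isopropyl β), and the cold buffered medium should prevent epimerisation and β-elimination of the C10 hydroxyl.

Step 15
Reactants: 20 (1αH,5βH,7αH)-4,4-(ethylenedioxy)-10α-hydroxy-15-norguaian-8-one
Product: 21 (1αH,5βH,7αH)-4,4-(ethylenedioxy)-15-norguaiane-8β,10α-diol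
Conditions: Me4NBH(OAc)3, MeCN/AcOH (1:1), −30 °C
Reagents that add atoms: none
Why: Evans–Saksena reduction: the triacetoxyborohydride binds the C10 hydroxyl and delivers hydride intramolecularly to the α face of the C8 ketone, giving the 1,3-anti diol (8β-OH); this is also the face anti to the adjacent β-isopropyl group.

Step 16
Reactants: 22 isovanillic acid (3-hydroxy-4-methoxybenzoic acid)
Product: 24 3-(tert-butyldimethylsilyloxy)-4-methoxybenzoic acid, via bis-silyl compound 23 (not isolated)
Conditions: TBSCl, imidazole, DMF, rt; then AcOH/THF/H2O (3:1:1), rt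
Reagents that add atoms: tert-butyldimethylsilyl chloride, CC(C)(C)[Si](C)(C)Cl
Why: Bis-silylation followed by selective hydrolysis of the labile silyl ester leaves the phenol as an aryl silyl ether that should survive steps 17–21.

Step 17
Reactants: 21 (1αH,5βH,7αH)-4,4-(ethylenedioxy)-15-norguaiane-8β,10α-diol; 24 3-(tert-butyldimethylsilyloxy)-4-methoxybenzoic acid
Product: 25 (1αH,5βH,7αH)-4,4-(ethylenedioxy)-10α-hydroxy-15-norguaian-8β-yl 3-(tert-butyldimethylsilyloxy)-4-methoxybenzoate
Conditions: DCC, DMAP (1 equiv), CH2Cl2, rt
Reagents that add atoms: none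
Why: Steglich esterification acylates the secondary C8 hydroxyl; the tertiary C10 hydroxyl is too hindered to compete, and the anti-1,3 relationship rules out later acyl migration.

Step 18
Reactants: 25 (1αH,5βH,7αH)-4,4-(ethylenedioxy)-10α-hydroxy-15-norguaian-8β-yl 3-(tert-butyldimethylsilyloxy)-4-methoxybenzoate
Product: 26 (1αH,5βH,7αH)-10α-hydroxy-4-oxo-15-norguaian-8β-yl 3-(tert-butyldimethylsilyloxy)-4-methoxybenzoate
Conditions: PPTS, acetone/H2O (10:1), 40 °C
Reagents that add atoms: water, O
Why: Mildly acidic acetal hydrolysis unmasks the C4 ketone; the pyridinium salt is too weak an acid to dehydrate the tertiary alcohol, cleave the aryl silyl ether or enolise C5 at a significant rate.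

Step 19
Reactants: 26 (1αH,5βH,7αH)-10α-hydroxy-4-oxo-15-norguaian-8β-yl 3-(tert-butyldimethylsilyloxy)-4-methoxybenzoate
Product: 27 (1αH,5βH,7αH)-10α-hydroxy-4-(trifluoromethylsulfonyloxy)-15-norguai-3-en-8β-yl 3-(tert-butyldimethylsilyloxy)-4-methoxybenzoate
Conditions: KN(SiMe3)2 (2.2 equiv), THF, −78 °C; PhNTf2, −78 to −40 °C
Reagents that add atoms: N-phenylbis(trifluoromethanesulfonimide), O=S(=O)(N(c1ccccc1)S(=O)(=O)C(F)(F)F)C(F)(F)F
Why: Kinetic deprotonation with the hindered amide removes a C3 proton, not the ring-fusion H5 (the first equivalent is taken by the C10 hydroxyl), and O-sulfonylation traps the Δ3-enolate as the enol triflate without equilibration, so C5 should keep its configuration.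

Step 20
Reactants: 27 (1αH,5βH,7αH)-10α-hydroxy-4-(trifluoromethylsulfonyloxy)-15-norguai-3-en-8β-yl 3-(tert-butyldimethylsilyloxy)-4-methoxybenzoate
Product: 28 (1αH,5βH,7αH)-10α-hydroxyguai-3-en-8β-yl 3-(tert-butyldimethylsilyloxy)-4-methoxybenzoate
Conditions: Me2Zn, Pd(PPh3)4 (5 mol %), THF, 0 °C to rt
Reagents that add atoms: dimethylzinc, C[Zn]C
Why: Negishi cross-coupling (oxidative addition of zerovalent palladium into the C–OTf bond, transmetalation from zinc, reductive elimination) replaces the triflate by C15 with the alkene fixed at C3=C4; ester and silyl ether are tolerated.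

Step 21
Reactants: 28 (1αH,5βH,7αH)-10α-hydroxyguai-3-en-8β-yl 3-(tert-butyldimethylsilyloxy)-4-methoxybenzoate
Product: 29 (1αH,5βH,7αH)-3α,4α-epoxy-10α-hydroxyguaian-8β-yl 3-(tert-butyldimethylsilyloxy)-4-methoxybenzoate
Conditions: VO(acac)2 (5 mol %), t-BuOOH, CH2Cl2, 0 °C to rt
Reagents that add atoms: tert-butyl hydroperoxide, CC(C)(C)OO
Why: Hydroxyl-directed epoxidation: the C10 carbinol, which points toward C2 on the α side of the five-membered ring, binds the vanadium peroxide and should deliver oxygen to the α face of the only alkene, against the steric preference for the β face set by C6; the cis epoxy alcohol cannot cyclise because backside attack is geometrically impossible.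

Step 22
Reactants: 29 (1αH,5βH,7αH)-3α,4α-epoxy-10α-hydroxyguaian-8β-yl 3-(tert-butyldimethylsilyloxy)-4-methoxybenzoate
Product: 30 (1αH,5βH,7αH)-3α,4α-epoxy-10α-hydroxyguaian-8β-yl 3-hydroxy-4-methoxybenzoate (CNP0264062.2)
Conditions: Bu4NF, AcOH, THF, 0 °C
Reagents that add atoms: none
Why: Buffered fluoride cleaves the aryl silyl ether selectively; epoxide, tertiary alcohol and benzoate ester should be stable at 0 °C under these nearly neutral conditions.

## Compound list

1 | 3-ethoxycyclopent-2-en-1-one | CCOC1=CC(=O)CC1 | starting material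
2 | methyl acetate | COC(C)=O | starting material
3 | methyl 2-(3-ethoxy-1-hydroxycyclopent-2-en-1-yl)acetate (racemic, not isolated) | CCOC1=CC(O)(CC(=O)OC)CC1 | intermediate
4 | methyl 2-(3-oxocyclopent-1-en-1-yl)acetate | COC(=O)CC1=CC(=O)CC1 | intermediate
5 | methyl 2-(1,4-dioxaspiro[4.4]non-6-en-7-yl)acetate | COC(=O)CC1=CC2(OCCO2)CC1 | intermediate
6 | methyl 2-diazo-2-(1,4-dioxaspiro[4.4]non-6-en-7-yl)acetate | COC(=O)C(=[N+]=[N-])C1=CC2(OCCO2)CC1 | intermediate
7 | 3-methylbutanal | CC(C)CC=O | starting material
8 | 3-methyl-2-methylidenebutanal | CC(C)C(=C)C=O | intermediate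
9 | 4-methyl-3-methylidenepentan-2-ol (racemic) | CC(O)C(=C)C(C)C | intermediate
10 | 4-methyl-3-methylidenepentan-2-one | CC(=O)C(=C)C(C)C | intermediate
11 | tert-butyldimethyl[(4-methyl-3-methylidenepent-1-en-2-yl)oxy]silane | C=C(O[Si](C)(C)C(C)(C)C)C(=C)C(C)C | intermediate
12 | methyl (1S,2R)-2-(tert-butyldimethylsilyloxy)-1-(1,4-dioxaspiro[4.4]non-6-en-7-yl)-2-(3-methylbut-1-en-2-yl)cyclopropane-1-carboxylate (alkenyl groups cis, not isolated) | C=C(C(C)C)[C@]1(O[Si](C)(C)C(C)(C)C)C[C@]1(C(=O)OC)C1=CC2(OCCO2)CC1 | intermediate
13 | methyl (5S)-8-(tert-butyldimethylsilyloxy)-4,4-(ethylenedioxy)-15-norguaia-1(10),7-dien-14-oate | COC(=O)C1=C2CCC3(OCCO3)[C@H]2CC(C(C)C)=C(O[Si](C)(C)C(C)(C)C)C1 | intermediate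
14 | methyl (1αH,5βH)-8-(tert-butyldimethylsilyloxy)-4,4-(ethylenedioxy)-15-norguai-7-en-14-oate (C10 epimers) | CC(C)(C)[Si](C)(C)OC=2CC(C(=O)OC)[C@@H]3CCC4(OCCO4)[C@H]3CC=2C(C)C | intermediate
15 | methyl (1αH,5βH)-8-(tert-butyldimethylsilyloxy)-4,4-(ethylenedioxy)-10α-hydroxy-15-norguai-7-en-14-oate | CC(C)(C)[Si](C)(C)OC=2C[C@@](C(=O)OC)(O)[C@@H]3CCC4(OCCO4)[C@H]3CC=2C(C)C | intermediate
16 | (1αH,5βH)-8-(tert-butyldimethylsilyloxy)-4,4-(ethylenedioxy)-15-norguai-7-ene-10α,14-diol | CC(C)(C)[Si](C)(C)OC=2C[C@@](CO)(O)[C@@H]3CCC4(OCCO4)[C@H]3CC=2C(C)C | intermediate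
17 | 14-(4-methylbenzenesulfonate) of 16 | CC(C)(C)[Si](C)(C)OC=2C[C@@](COS(=O)(=O)c5ccc(C)cc5)(O)[C@@H]3CCC4(OCCO4)[C@H]3CC=2C(C)C | intermediate
18 | (1αH,5βH)-10α,14-epoxy-8-(tert-butyldimethylsilyloxy)-4,4-(ethylenedioxy)-15-norguai-7-ene (not isolated) | CC(C)(C)[Si](C)(C)OC=2C[C@@]5(OC5)[C@@H]3CCC4(OCCO4)[C@H]3CC=2C(C)C | intermediate
19 | (1αH,5βH)-8-(tert-butyldimethylsilyloxy)-4,4-(ethylenedioxy)-15-norguai-7-en-10α-ol | CC(C)(C)[Si](C)(C)OC=2C[C@@](C)(O)[C@@H]3CCC4(OCCO4)[C@H]3CC=2C(C)C | intermediate
20 | (1αH,5βH,7αH)-4,4-(ethylenedioxy)-10α-hydroxy-15-norguaian-8-one | O=C2C[C@@](C)(O)[C@@H]3CCC4(OCCO4)[C@H]3C[C@@H]2C(C)C | intermediate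
21 | (1αH,5βH,7αH)-4,4-(ethylenedioxy)-15-norguaiane-8β,10α-diol | O[C@@H]2C[C@@](C)(O)[C@@H]3CCC4(OCCO4)[C@H]3C[C@@H]2C(C)C | intermediate
22 | isovanillic acid | COc1ccc(C(=O)O)cc1O | starting material
23 | tert-butyldimethylsilyl 3-(tert-butyldimethylsilyloxy)-4-methoxybenzoate (not isolated) | COc1ccc(C(=O)O[Si](C)(C)C(C)(C)C)cc1O[Si](C)(C)C(C)(C)C | intermediate
24 | 3-(tert-butyldimethylsilyloxy)-4-methoxybenzoic acid | COc1ccc(C(=O)O)cc1O[Si](C)(C)C(C)(C)C | intermediate
25 | (1αH,5βH,7αH)-4,4-(ethylenedioxy)-10α-hydroxy-15-norguaian-8β-yl 3-(tert-butyldimethylsilyloxy)-4-methoxybenzoate | COc1ccc(C(=O)O[C@@H]2C[C@@](C)(O)[C@@H]3CCC4(OCCO4)[C@H]3C[C@@H]2C(C)C)cc1O[Si](C)(C)C(C)(C)C | intermediate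
26 | (1αH,5βH,7αH)-10α-hydroxy-4-oxo-15-norguaian-8β-yl 3-(tert-butyldimethylsilyloxy)-4-methoxybenzoate | COc1ccc(C(=O)O[C@@H]2C[C@@](C)(O)[C@@H]3CCC(=O)[C@H]3C[C@@H]2C(C)C)cc1O[Si](C)(C)C(C)(C)C | intermediate
27 | (1αH,5βH,7αH)-10α-hydroxy-4-(trifluoromethylsulfonyloxy)-15-norguai-3-en-8β-yl 3-(tert-butyldimethylsilyloxy)-4-methoxybenzoate | COc1ccc(C(=O)O[C@@H]2C[C@@](C)(O)[C@@H]3CC=C(OS(=O)(=O)C(F)(F)F)[C@H]3C[C@@H]2C(C)C)cc1O[Si](C)(C)C(C)(C)C | intermediate
28 | (1αH,5βH,7αH)-10α-hydroxyguai-3-en-8β-yl 3-(tert-butyldimethylsilyloxy)-4-methoxybenzoate | COc1ccc(C(=O)O[C@@H]2C[C@@](C)(O)[C@@H]3CC=C(C)[C@H]3C[C@@H]2C(C)C)cc1O[Si](C)(C)C(C)(C)C | intermediate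
29 | (1αH,5βH,7αH)-3α,4α-epoxy-10α-hydroxyguaian-8β-yl 3-(tert-butyldimethylsilyloxy)-4-methoxybenzoate | COc1ccc(C(=O)O[C@@H]2C[C@@](C)(O)[C@@H]3C[C@H]4O[C@@]4(C)[C@H]3C[C@@H]2C(C)C)cc1O[Si](C)(C)C(C)(C)C | intermediate
30 | (1αH,5βH,7αH)-3α,4α-epoxy-10α-hydroxyguaian-8β-yl 3-hydroxy-4-methoxybenzoate (CNP0264062.2) | COc1ccc(C(=O)O[C@@H]2C[C@@](C)(O)[C@@H]3C[C@H]4O[C@@]4(C)[C@H]3C[C@@H]2C(C)C)cc1O | target

## Step count and least certain steps

Total: 22 steps. Longest linear sequence: 18 steps (7 to 30 through steps 4–15 and 17–22).

Step 8 (key step). Most likely failures: loss of site selectivity between the two 1,1-disubstituted alkenes of the cross-conjugated diene; low enantioselectivity with this hindered enol ether; ring-opening of the donor–acceptor cyclopropane before it rearranges. Fallback with auxiliary instead of catalyst control: setting out from 5, transesterification with whichever pantolactone enantiomer delivers (5S)-13 (Ti(OiPr)4, toluene, removal of methanol) would give the pantolactonyl ester F1. Diazo transfer as in step 3 would give diazo ester F2. Dirhodium tetraoctanoate, Rh2(O2CC7H15)4, with 11 would give the Cope product as pantolactonyl ester F3, whose diastereomers can be separated. Neutral methanolysis (Ti(OiPr)4, MeOH) comes back to 13.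

Step 9. Most likely failures: protonation of C1 from the open β face giving the cis fusion; γ-deprotonation at C5 before electron transfer, eroding the only stereocentre; over-reduction of the ester. Fallback under thermodynamic control: setting out from 13, Bu4NF/AcOH would unmask the C8 ketone to give keto enoate F4. DBU would move the alkene to C9=C10, giving the doubly conjugated oxo-enoate F5, in which C1 is a γ-carbon and can equilibrate to the trans fusion. Zn in AcOH would reduce the ene-dicarbonyl unit to keto ester F6. Silylation under equilibrating conditions (TBSOTf, Et3N, rt) toward the more substituted C7=C8 enol ether comes back to 14.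

Step 10. Most likely failures: poor facial selectivity on the exocyclic enolate (axial against equatorial attack); addition of the enolate to the sulfonimine by-product. Fallback that adds carbon to a ketone instead of oxygen to an enolate: setting out from 16, used as its C10 epimer mixture, NaIO4 (THF/H2O) would cleave the glycol to the 14-nor ketone F7. Precomplexation with the bulky aluminium phenoxide MeAl(OC6H2-2,6-tBu2-4-Me)2 followed by MeLi at −78 °C should force axial delivery of methyl to the β face (equatorial α-hydroxyl) and comes back to 19.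

Step 14. Most likely failures: poor facial selectivity in the protonation of C7; later epimerisation next to the ketone; β-elimination of the tertiary hydroxyl. Fallback that sets C7 by directed hydrogenation: setting out from 19, Saegusa–Ito oxidation (Pd(OAc)2, MeCN) would give the C6=C7 enone F8. Hydrogenation with [Ir(cod)(PCy3)(py)]PF6 (H2, CH2Cl2), bound by the C10 hydroxyl on the α face, should add H7 from that face and comes back to 20.

Step 21. Most likely failure: poor facial selectivity, because the tertiary carbinol may deliver the oxidant too slowly to overcome the steric bias from C6 toward the β face. Fallback by reagent control: setting out from 28, a Shi epoxidation (fructose-derived chiral ketone, or its enantiomer, chosen for the α face; Oxone, buffered MeCN/H2O) comes back to 29 directly.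

## Further compounds

F1 | step 8 | 4,4-dimethyl-2-oxooxolan-3-yl 2-(1,4-dioxaspiro[4.4]non-6-en-7-yl)acetate (one enantiomer; the SMILES of F1–F3 omit the stereocentre of pantolactone) | CC1(C)COC(=O)C1OC(=O)CC2=CC3(OCCO3)CC2
F2 | step 8 | 4,4-dimethyl-2-oxooxolan-3-yl 2-diazo-2-(1,4-dioxaspiro[4.4]non-6-en-7-yl)acetate | CC1(C)COC(=O)C1OC(=O)C(=[N+]=[N-])C2=CC3(OCCO3)CC2
F3 | step 8 | 4,4-dimethyl-2-oxooxolan-3-yl (5S)-8-(tert-butyldimethylsilyloxy)-4,4-(ethylenedioxy)-15-norguaia-1(10),7-dien-14-oate | CC1(C)COC(=O)C1OC(=O)C2=C3CCC4(OCCO4)[C@H]3CC(C(C)C)=C(O[Si](C)(C)C(C)(C)C)C2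
F4 | step 9 | methyl (5S)-4,4-(ethylenedioxy)-8-oxo-15-norguai-1(10)-en-14-oate (C7 epimers) | COC(=O)C1=C2CCC3(OCCO3)[C@H]2CC(C(C)C)C(=O)C1
F5 | step 9 | methyl (1αH,5βH)-4,4-(ethylenedioxy)-8-oxo-15-norguai-9-en-14-oate (C7 epimers) | O=C2C=C(C(=O)OC)[C@@H]3CCC4(OCCO4)[C@H]3CC2C(C)C
F6 | step 9 | methyl (1αH,5βH)-4,4-(ethylenedioxy)-8-oxo-15-norguaian-14-oate (C7 and C10 epimers) | O=C2CC(C(=O)OC)[C@@H]3CCC4(OCCO4)[C@H]3CC2C(C)C
F7 | step 10 | (1αH,5βH)-8-(tert-butyldimethylsilyloxy)-4,4-(ethylenedioxy)-14,15-dinorguai-7-en-10-one | CC(C)(C)[Si](C)(C)OC=2CC(=O)[C@@H]3CCC4(OCCO4)[C@H]3CC=2C(C)C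
F8 | step 14 | (1αH,5βH)-4,4-(ethylenedioxy)-10α-hydroxy-15-norguai-6-en-8-one | O=C2C[C@@](C)(O)[C@@H]3CCC4(OCCO4)[C@H]3C=C2C(C)C
F0 | step 21 | none | none
A1 | alternative 1 | (1(10)E,4E)-germacra-1(10),4,7(11)-trien-8-one | C/C1=C\CC/C(C)=C/CC(=C(C)C)C(=O)C1
A2 | alternative 1 | trans-4,5-epoxide of A1 (one enantiomer) | C/C1=C\CC[C@]2(C)O[C@H]2CC(=C(C)C)C(=O)C1
A3 | alternative 1 | 4-hydroxy-1,5-trans-guaia-7(11),10(14)-dien-8-one | O=C1CC(=C)[C@@H]2CC[C@](C)(O)[C@H]2CC1=C(C)C
A4 | alternative 2 | cis-6-(tert-butyldimethylsilyloxy)-5-isopropylcyclohept-2-en-1-one (one enantiomer) | O=C1C=CC[C@H](C(C)C)[C@H](O[Si](C)(C)C(C)(C)C)C1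
A5 | alternative 2 | 3-[(trimethylsilyl)methyl]but-3-en-2-yl acetate (racemic) | CC(OC(C)=O)C(=C)C[Si](C)(C)C
A6 | alternative 2 | trans-fused 8-(tert-butyldimethylsilyloxy)-3-methylidene-14-norguaian-10-one | O=C1[C@@H]2CC(=C)[C@H](C)[C@H]2C[C@H](C(C)C)[C@H](O[Si](C)(C)C(C)(C)C)C1
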